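**Retrosynthetic overview**
1. Route numbering: C1 quaternary C–CH3, C2 CH2, C3 CH–OAc, C4 C(OH)iPr, C5 ring-fusion CH, C6 CH–O-aroyl, C7=C8(CH3), C9 CH2, C10 CH–OH; five-membered ring C1–C5, seven-membered ring C1, C5–C10. The strategy rests on quaternary C1: it carries the methyl and lies between C10 and C5, so it is C2 of a prochiral 2-methylcycloheptane-1,3-dione whose two enantiotopic carbonyls become C10 and C5.
2. Key disconnection: the C4–C5 bond of bicyclic enedione 10 (aldol condensation), back to triketone 8; a chiral amine picks one ring carbonyl, closes the five-membered ring and fixes C1.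
3. Triketone 8 comes from cycloheptane-1,3-dione by C-methylation and C-alkylation with 1-bromo-4-methylpentan-2-one (from isovaleryl chloride).
4. After the aldol: C10–OH by ketone reduction; C6 oxygen by γ-oxidation of the cyclopentenone; cis ring fusion (C5–H) and the C3=C4 alkene by Pd-formate 1,3-transposition; cis-diol by OsO4; C7=C8(CH3) by Saegusa/cuprate/Saegusa on the C6 ketone; then 1,2-reduction and esters.
5. Ring order: the seven-membered ring is bought, the five-membered ring is closed in step 4; every other stereocentre is derived from C1.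

Key step: step 4

Assumptions:
- 4-(tert-Butyldimethylsilyloxy)benzoic acid 29 is taken as a catalogue compound (otherwise one operation from 4-hydroxybenzoic acid).
- The C6 carbinol configuration made in step 7 is irrelevant because C6 becomes a ketone in step 15; compounds 14–21 are drawn without a C6 descriptor.
- β is the face of the bicycle that carries the C1 methyl, α the opposite face. Target in route numbering: (1S,3S,4R,5R,6S,10S); 5-H, 3-OAc, 4-OH and 10-OH are β, the 6-aroyloxy group is α.

**Step 1**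
Reactants: 1 cycloheptane-1,3-dione; 2 iodomethane
Product: 3 2-methylcycloheptane-1,3-dione
Conditions: K2CO3, acetone, 40 °C
Reagents that add atoms: none
Why: C-alkylation of the stabilised 1,3-dione enolate (the seven-ring dione is largely ketonic, which favours C- over O-methylation), with mono-methylation held by stoichiometry.

**Step 2**
Reactants: 4 3-methylbutanoyl chloride (isovaleryl chloride); 5 (trimethylsilyl)diazomethane
Product: 7 1-bromo-4-methylpentan-2-one, via diazoketone 6 (not isolated)
Conditions: TMSCHN2 (2 equiv), THF/MeCN, 0 °C → rt; then 48% aq HBr, 0 °C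
Reagents that add atoms: hydrogen bromide, Br
Why: Acylation of the diazoalkane (Arndt–Eistert-type diazoketone synthesis) and then protonation with SN2 loss of N2 to bromide gives the bromomethyl ketone regiospecifically.

**Step 3**
Reactants: 3 2-methylcycloheptane-1,3-dione; 7 1-bromo-4-methylpentan-2-one
Product: 8 2-methyl-2-(4-methyl-2-oxopentyl)cycloheptane-1,3-dione
Conditions: Cs2CO3, NaI (cat.), MeCN, 0 °C → rt
Reagents that add atoms: none
Why: SN2 C-alkylation of the 2-methyl-1,3-dione enolate by a soft, reactive α-halo ketone (iodide catalysis) builds quaternary C1, which remains prochiral; no stereocentre is formed.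

**Step 4 (key step)**
Reactants: 8 2-methyl-2-(4-methyl-2-oxopentyl)cycloheptane-1,3-dione
Product: 10 (1S)-4-isopropyl-1-methylbicyclo[5.3.0]dec-4-ene-3,10-dione, via ketol 9 (not isolated)
Conditions: phenylalanine (1.0 equiv, as the single enantiomer that gives (1S)-10), (1S)-(+)-10-camphorsulfonic acid (0.5 equiv), DMF, 30 → 70 °C
Reagents that add atoms: none
Why: Proposed new method: the primary amine condenses with the side-chain ketone C3 and the iminium tautomerises to the enamine C3=C4 (an enamine on the neopentyl C2 side could only close a three-membered ring); its carbon C4, which bears the isopropyl group, adds to one of the two enantiotopic ring carbonyls (C5), held and activated by a hydrogen bond from the carboxylic acid, to give ketol 9, which the sulfonic acid co-catalyst dehydrates to the tetrasubstituted enone 10 with release of the amino acid. The closest known reactions are the Hajos–Parrish–Eder–Sauer–Wiechert aldol, the primary-amine/acid desymmetrising aldols of 2,2-disubstituted cyclic 1,3-diones that close six-membered rings, and the base-mediated 1,4-diketone to cyclopentenone condensation. The five-membered ring C1–C2–C3–C4–C5 closes in the 5-(enolendo)-exo-trig mode, strained but the geometry of every 1,4-diketone cyclopentenone aldol; a primary-amine (N–H) enamine is chosen because it is small and can twist as the ring closes. C1, the only stereocentre that survives, is set by which enantiotopic C=O the catalyst-bound enamine reaches in the carboxylate-directed transition state; the sense of induction is not assigned in advance, both enantiomers of the amino acid being equally available, and C4/C5 of the ketol vanish on dehydration. The step needs enantiotopic-group selectivity over a racemic background, so it is run under acid and not base; the substrate keeps it clean because quaternary C1 blocks Paal–Knorr pyrrole or furan formation, bridged ketols from ring-ketone enamines cannot dehydrate and revert, and the conjugated enone is the thermodynamic sink.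

**Step 5**
Reactants: 10 (1S)-4-isopropyl-1-methylbicyclo[5.3.0]dec-4-ene-3,10-dione
Product: 11 (1S,10S)-10β-hydroxy-4-isopropyl-1-methylbicyclo[5.3.0]dec-4-en-3-one
Conditions: NaBH4 (0.3 equiv), EtOH, −20 °C
Reagents that add atoms: none
Why: Chemoselective borohydride reduction of the saturated ketone beside a hindered tetrasubstituted enone, as in the Hajos–Parrish and Wieland–Miescher series; hydride adds to C10 anti to the pseudo-axial C1 methyl, so the hydroxyl is cis (β) to it.

**Step 6**
Reactants: 11 (1S,10S)-10β-hydroxy enone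
Product: 12 10β-(tert-butyldimethylsilyloxy)-4-isopropyl-1-methylbicyclo[5.3.0]dec-4-en-3-one
Conditions: TBSOTf, 2,6-lutidine, CH2Cl2, −78 → 0 °C
Reagents that add atoms: tert-butyldimethylsilyl triflate, CC(C)(C)[Si](C)(C)OS(=O)(=O)C(F)(F)F
Why: A silyl triflate with a hindered pyridine base silylates the neopentyl-type secondary alcohol without enolising the enone, and the TBS ether is carried to the last step.

**Step 7**
Reactants: 12 10β-TBS-oxy enone
Product: 14 10β-(TBS-oxy)-6-hydroxy-4-isopropyl-1-methylbicyclo[5.3.0]dec-4-en-3-one, via TMS dienol ether 13 (not isolated)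
Conditions: TMSOTf, Et3N, CH2Cl2, −78 → −20 °C; then mCPBA, NaHCO3, CH2Cl2/hexane, −20 °C; aq citric acid work-up
Reagents that add atoms: 3-chloroperoxybenzoic acid, OOC(=O)c1cccc(Cl)c1
Why: Vinylogous Rubottom oxidation: O-silylation and γ-deprotonation should give the extended 3-silyloxy-3,5-diene (the α′ methylene C2 is shielded by quaternary C1 and the dienol ether is used at once), and the peracid attacks its terminal carbon C6 because C4 is fully substituted, the silyloxy cation collapsing to the γ-hydroxy enone.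

**Step 8**
Reactants: 14 6-hydroxy enone
Product: 15 10β-(TBS-oxy)-6-(triethylsilyloxy)-4-isopropyl-1-methylbicyclo[5.3.0]dec-4-en-3-one
Conditions: TESCl, imidazole, DMAP (cat.), DMF, rt
Reagents that add atoms: chlorotriethylsilane, CC[Si](Cl)(CC)CC
Why: Standard silylation; a TES ether is not ionised by Pd(0) in step 11 and can later be removed beside the hindered C10 TBS ether.

**Step 9**
Reactants: 15 6-TES-oxy enone
Product: 16 (3R)-3α-hydroxy-10β-(TBS-oxy)-6-(TES-oxy)-4-isopropyl-1-methylbicyclo[5.3.0]dec-4-ene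
Conditions: (S)-Me-CBS oxazaborolidine (0.5 equiv), catecholborane, toluene/CH2Cl2, −78 → −40 °C
Reagents that add atoms: none
Why: Corey–Bakshi–Shibata reduction under reagent control: the α-isopropyl alkene carbon C4 is the large and the C2 methylene the small substituent, so the (S)-catalyst delivers hydride to the β face of C3 and gives the 3α (3R) allylic alcohol, while the tetrasubstituted alkene rules out hydroboration and 1,4-reduction.

**Step 10**
Reactants: 16 3α-allylic alcohol
Product: 17 3α-formyloxy-10β-(TBS-oxy)-6-(TES-oxy)-4-isopropyl-1-methylbicyclo[5.3.0]dec-4-ene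
Conditions: HCO2H, DCC, DMAP (cat.), CH2Cl2, 0 °C
Reagents that add atoms: formic acid, OC=O
Why: Carbodiimide (Steglich-type) formylation of the secondary alcohol proceeds with retention at C3.

**Step 11**
Reactants: 17 3α-allylic formate
Product: 18 10β-(TBS-oxy)-6-(TES-oxy)-4-isopropyl-1-methyl-5β-H-bicyclo[5.3.0]dec-3-ene (cis-fused)
Conditions: Pd(OAc)2 (10 mol %), n-Bu3P (40 mol %), THF, rt → 45 °C
Reagents that add atoms: none
Why: Tsuji–Mandai hydrogenolysis of an allylic formate with 1,3-transposition: Pd(0) ionises the 3α-formate with inversion to a β-face π-allyl complex, decarboxylation gives Pd–H, and hydride passes from palladium to the more substituted terminus C5 on the β face, which sets the cis ring fusion (5-H cis to the C1 methyl) and leaves the C3=C4 alkene.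

**Step 12**
Reactants: 18 cis-fused Δ3-alkene
Product: 19 3β,4β-dihydroxy-10β-(TBS-oxy)-6-(TES-oxy)-4α-isopropyl-1-methyl-5β-H-bicyclo[5.3.0]decane
Conditions: OsO4 (5 mol %), NMO, acetone/H2O (4:1), rt; aq Na2SO3
Reagents that add atoms: osmium tetroxide (catalytic oxygen carrier), O=[Os](=O)(=O)=O; N-methylmorpholine N-oxide, C[N+]1([O-])CCOCC1; water, O
Why: Upjohn cis-dihydroxylation of the only alkene; OsO4 adds to the convex β face of the cis-fused bicycle, anti to the allylic C5–C6 bond and the seven-membered ring that covers the α face, giving the 3β,4β-diol with isopropyl α.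

**Step 13**
Reactants: 19 3β,4β-diol
Product: 20 3β-acetoxy-4β-hydroxy-10β-(TBS-oxy)-6-(TES-oxy)-4α-isopropyl-1-methyl-5β-H-bicyclo[5.3.0]decane
Conditions: Ac2O, pyridine, DMAP (cat.), CH2Cl2, 0 °C → rt
Reagents that add atoms: acetic anhydride, CC(=O)OC(C)=O
Why: DMAP-catalysed acylation takes the secondary C3 hydroxyl and leaves the tertiary, hindered C4 hydroxyl untouched.

**Step 14**
Reactants: 20 3β-acetate 6-TES ether
Product: 21 3β-acetoxy-4β,6-dihydroxy-10β-(TBS-oxy)-4α-isopropyl-1-methyl-5β-H-bicyclo[5.3.0]decane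
Conditions: PPTS (cat.), MeOH/CH2Cl2, 0 °C → rt
Reagents that add atoms: none
Why: Mild acid methanolysis cleaves the secondary TES ether much faster than the neopentyl-type C10 TBS ether and does not touch the acetate.

**Step 15**
Reactants: 21 6-alcohol
Product: 22 3β-acetoxy-4β-hydroxy-10β-(TBS-oxy)-4α-isopropyl-1-methyl-5β-H-bicyclo[5.3.0]decan-6-one
Conditions: Dess–Martin periodinane, NaHCO3, CH2Cl2, 0 °C → rt
Reagents that add atoms: none
Why: Dess–Martin oxidation under buffered, non-enolising conditions preserves the C5 centre and the β-hydroxy ketone.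

**Step 16**
Reactants: 22 6-ketone
Product: 24 3β-acetoxy-10β-(TBS-oxy)-4β-(trimethylsilyloxy)-4α-isopropyl-1-methyl-5β-H-bicyclo[5.3.0]dec-7-en-6-one, via C6 TMS enol ether 23 (not isolated)
Conditions: TMSOTf, Et3N, CH2Cl2, −20 → 0 °C; then Pd(OAc)2 (1.1 equiv), MeCN, rt
Reagents that add atoms: trimethylsilyl triflate, C[Si](C)(C)OS(=O)(=O)C(F)(F)F
Why: Saegusa–Ito dehydrogenation: soft enolisation takes the accessible C7 hydrogen (C5–H lies between two fully substituted carbons and its enol ether would be a strained tetrasubstituted alkene) and silylates the tertiary hydroxyl, and Pd(II) then gives the C7=C8 enone without strong base, so C5 does not epimerise and no retro-aldol occurs.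

**Step 17**
Reactants: 24 C4-O-TMS 7-en-6-one
Product: 27 3β-acetoxy-4β-hydroxy-10β-(TBS-oxy)-4α-isopropyl-1,8-dimethyl-5β-H-bicyclo[5.3.0]dec-7-en-6-one, via C8-methyl TMS enol ether 25 (not isolated), via C4-O-TMS enone 26 (not isolated)
Conditions: Me2CuLi (MeLi, CuI), TMSCl, THF, −78 °C; then Pd(OAc)2 (1.1 equiv), MeCN, rt; then citric acid, MeOH, 0 °C
Reagents that add atoms: lithium dimethylcuprate, [Li+].C[Cu-]C
Why: Gilman 1,4-addition with TMSCl puts the methyl on C8 and traps the enolate regiospecifically as the C6–C7 silyl enol ether, whose Saegusa–Ito oxidation re-forms the enone with the C8 methyl in place (the transient C8 centre is destroyed), and the acidic work-up frees the tertiary hydroxyl.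

**Step 18**
Reactants: 27 8-methyl-7-en-6-one
Product: 28 3β-acetoxy-4β,6α-dihydroxy-10β-(TBS-oxy)-4α-isopropyl-1,8-dimethyl-5β-H-bicyclo[5.3.0]dec-7-ene
Conditions: NaBH4, CeCl3·7H2O, MeOH, −78 °C
Reagents that add atoms: none
Why: Luche 1,2-reduction of the enone; hydride should attack C6 from the convex β face, anti to the five-membered ring and the α-isopropyl group on C4, to give the 6α-alcohol, and the epimer, if formed, would be esterified with inversion under Mitsunobu conditions.

**Step 19**
Reactants: 28 6α-allylic alcohol; 29 4-(tert-butyldimethylsilyloxy)benzoic acid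
Product: 31 3β-acetoxy-4β-hydroxy-10β-(TBS-oxy)-4α-isopropyl-1,8-dimethyl-5β-H-bicyclo[5.3.0]dec-7-en-6α-yl 4-(TBS-oxy)benzoate, via mixed anhydride 30 (not isolated)
Conditions: 29, 2,4,6-trichlorobenzoyl chloride, Et3N, THF, rt; then 28, DMAP, toluene, rt → 40 °C
Reagents that add atoms: none
Why: Yamaguchi esterification acylates the hindered secondary allylic C6 hydroxyl with retention while the tertiary C4 hydroxyl is inert.

**Step 20**
Reactants: 31 bis-TBS ester
Product: 32 CNP0146780.2, (1S,3S,4R,5R,6S,10S)-3-acetoxy-4,10-dihydroxy-4-isopropyl-1,8-dimethylbicyclo[5.3.0]dec-7-en-6-yl 4-hydroxybenzoate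
Conditions: HF·pyridine, pyridine/THF, 0 °C → rt
Reagents that add atoms: none
Why: Fluoride cleaves the aryl and the secondary silyl ether, and buffered HF·pyridine leaves the acetate, the allylic aroyl ester and the tertiary alcohol intact.

**Compound list**
1 | cycloheptane-1,3-dione | O=C1CCCCC(=O)C1 | starting material
2 | iodomethane | CI | starting material
3 | 2-methylcycloheptane-1,3-dione | CC1C(=O)CCCCC1=O | intermediate
4 | 3-methylbutanoyl chloride | CC(C)CC(Cl)=O | starting material
5 | (trimethylsilyl)diazomethane | C[Si](C)(C)C=[N+]=[N-] | starting material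
6 | 1-diazo-4-methylpentan-2-one | CC(C)CC(=O)C=[N+]=[N-] | intermediate (not isolated)
7 | 1-bromo-4-methylpentan-2-one | CC(C)CC(=O)CBr | intermediate
8 | 2-methyl-2-(4-methyl-2-oxopentyl)cycloheptane-1,3-dione | CC(C)CC(=O)CC1(C)C(=O)CCCCC1=O | intermediate (key-step precursor)
9 | (1S)-5-hydroxy-4-isopropyl-1-methylbicyclo[5.3.0]decane-3,10-dione (ketol, C4/C5 epimers) | O=C1C[C@]2(C)C(=O)CCCCC2(O)C1C(C)C | intermediate (not isolated)
10 | (1S)-4-isopropyl-1-methylbicyclo[5.3.0]dec-4-ene-3,10-dione [(8aS)-8a-methyl-3-(propan-2-yl)-4,5,6,7-tetrahydroazulene-2,8(1H,8aH)-dione] | O=C1C[C@]2(C)C(=O)CCCCC2=C1C(C)C | intermediate (key-step product)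
11 | (1S,10S)-10β-hydroxy-4-isopropyl-1-methylbicyclo[5.3.0]dec-4-en-3-one | O=C1C[C@]2(C)[C@@H](O)CCCCC2=C1C(C)C | intermediate
12 | 10β-TBS ether of 11 | O=C1C[C@]2(C)[C@@H](O[Si](C)(C)C(C)(C)C)CCCCC2=C1C(C)C | intermediate
13 | 3-(trimethylsilyloxy)-3,5-diene from 12 | C[Si](C)(C)OC1=C(C(C)C)C2=CCCC[C@H](O[Si](C)(C)C(C)(C)C)[C@@]2(C)C1 | intermediate (not isolated)
14 | 6-hydroxy-10β-(TBS-oxy) enone (C6 open) | O=C1C[C@]2(C)[C@@H](O[Si](C)(C)C(C)(C)C)CCCC(O)C2=C1C(C)C | intermediate
15 | 6-(TES-oxy)-10β-(TBS-oxy) enone | O=C1C[C@]2(C)[C@@H](O[Si](C)(C)C(C)(C)C)CCCC(O[Si](CC)(CC)CC)C2=C1C(C)C | intermediate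
16 | (3R)-3α-allylic alcohol | O[C@@H]1C[C@]2(C)[C@@H](O[Si](C)(C)C(C)(C)C)CCCC(O[Si](CC)(CC)CC)C2=C1C(C)C | intermediate
17 | 3α-allylic formate | O=CO[C@@H]1C[C@]2(C)[C@@H](O[Si](C)(C)C(C)(C)C)CCCC(O[Si](CC)(CC)CC)C2=C1C(C)C | intermediate
18 | cis-fused Δ3-alkene, 5β-H | CC(C)C1=CC[C@]2(C)[C@@H](O[Si](C)(C)C(C)(C)C)CCCC(O[Si](CC)(CC)CC)[C@@H]21 | intermediate
19 | 3β,4β-diol | O[C@H]1C[C@]2(C)[C@@H](O[Si](C)(C)C(C)(C)C)CCCC(O[Si](CC)(CC)CC)[C@@H]2[C@]1(O)C(C)C | intermediate
20 | 3β-acetate, 4β-OH, 6-OTES | CC(=O)O[C@H]1C[C@]2(C)[C@@H](O[Si](C)(C)C(C)(C)C)CCCC(O[Si](CC)(CC)CC)[C@@H]2[C@]1(O)C(C)C | intermediate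
21 | 3β-acetate, 4β,6-diol | CC(=O)O[C@H]1C[C@]2(C)[C@@H](O[Si](C)(C)C(C)(C)C)CCCC(O)[C@@H]2[C@]1(O)C(C)C | intermediate
22 | 3β-acetate, 4β-OH, 6-ketone | CC(=O)O[C@H]1C[C@]2(C)[C@@H](O[Si](C)(C)C(C)(C)C)CCCC(=O)[C@@H]2[C@]1(O)C(C)C | intermediate
23 | C6 TMS enol ether, C4-O-TMS | CC(=O)O[C@H]1C[C@]2(C)[C@@H](O[Si](C)(C)C(C)(C)C)CCC=C(O[Si](C)(C)C)[C@@H]2[C@]1(O[Si](C)(C)C)C(C)C | intermediate (not isolated)
24 | C4-O-TMS 7-en-6-one | CC(=O)O[C@H]1C[C@]2(C)[C@@H](O[Si](C)(C)C(C)(C)C)CC=CC(=O)[C@@H]2[C@]1(O[Si](C)(C)C)C(C)C | intermediate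
25 | 8-methyl C6 TMS enol ether, C4-O-TMS (C8 open) | CC(=O)O[C@H]1C[C@]2(C)[C@@H](O[Si](C)(C)C(C)(C)C)CC(C)C=C(O[Si](C)(C)C)[C@@H]2[C@]1(O[Si](C)(C)C)C(C)C | intermediate (not isolated)
26 | C4-O-TMS 8-methyl-7-en-6-one | CC(=O)O[C@H]1C[C@]2(C)[C@@H](O[Si](C)(C)C(C)(C)C)CC(C)=CC(=O)[C@@H]2[C@]1(O[Si](C)(C)C)C(C)C | intermediate (not isolated)
27 | 8-methyl-7-en-6-one, 4β-OH | CC(=O)O[C@H]1C[C@]2(C)[C@@H](O[Si](C)(C)C(C)(C)C)CC(C)=CC(=O)[C@@H]2[C@]1(O)C(C)C | intermediate
28 | 6α-allylic alcohol | CC(=O)O[C@H]1C[C@]2(C)[C@@H](O[Si](C)(C)C(C)(C)C)CC(C)=C[C@H](O)[C@@H]2[C@]1(O)C(C)C | intermediate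
29 | 4-(tert-butyldimethylsilyloxy)benzoic acid | CC(C)(C)[Si](C)(C)Oc1ccc(cc1)C(O)=O | starting material
30 | 4-(TBS-oxy)benzoic 2,4,6-trichlorobenzoic anhydride | CC(C)(C)[Si](C)(C)Oc1ccc(cc1)C(=O)OC(=O)c1c(Cl)cc(Cl)cc1Cl | intermediate (not isolated)
31 | bis-TBS ether of the target | CC(=O)O[C@H]1C[C@]2(C)[C@@H](O[Si](C)(C)C(C)(C)C)CC(C)=C[C@H](OC(=O)c3ccc(O[Si](C)(C)C(C)(C)C)cc3)[C@@H]2[C@]1(O)C(C)C | intermediate
32 | CNP0146780.2 | CC(=O)O[C@H]1C[C@]2(C)[C@@H](O)CC(C)=C[C@H](OC(=O)c3ccc(O)cc3)[C@@H]2[C@]1(O)C(C)C | target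

**Totals**
Total step count: 20. Longest linear sequence: 19 steps (steps 1, 3–20, from cycloheptane-1,3-dione); step 2 is a one-step side branch.

**Steps most likely to fail**

1. Step 4 (proposed new method). The strained 5-enolendo closure may not turn over with the amino acid (the catalyst parks as a hemiaminal or in bridged ketols), or it may close with poor discrimination between the enantiotopic carbonyls. Fallback with known chemistry, from 8 back to 11: triketone 8 is cyclised without induction by the base-mediated 1,4-diketone cyclopentenone condensation (KOt-Bu cat., t-BuOH/THF, rt; a non-nucleophilic base spares the 1,3-dione from retro-Claisen cleavage) to the racemic enedione F1. NaBH4 (EtOH, −20 °C) gives the racemic cis-10-hydroxy enone F2. Acylation with (1S)-(−)-camphanic chloride (pyridine, DMAP) gives the camphanate F3 of the (1S,10S)-alcohol and the diastereomeric camphanate F4 of its enantiomer, which are separated by chromatography or crystallisation. Methanolysis of F3 (K2CO3, MeOH) returns to the route at 11.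

2. Step 7. Enolisation may go to the α′ carbon C2 and give the endocyclic 2-silyloxycyclopentadiene, so that the peracid oxidises C2 instead of C6; peracid attack at C4 is a lesser risk. Fallback, from 12 back to 14: dehydrogenation with chloranil (t-BuOH, reflux) can only run toward C6=C7 because C1 is quaternary and gives the 4,6-dien-3-one F5. Mukaiyama hydration (Mn(dpm)3 cat., PhSiH3, O2, i-PrOH/CH2Cl2, 0 °C) adds hydrogen to C7 and oxygen to the enone-stabilised C6 radical to give the C6 hydroperoxide F6, which PPh3 reduces to 14.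

3. Step 11. Ionisation of the hindered allylic formate on a tetrasubstituted alkene may be slow, β-hydride or β-silyloxy elimination may give dienes, or π–σ–π isomerisation may erode the transfer of configuration to C5. Fallback, from 16 back to 18: Myers reductive transposition. Mitsunobu reaction of 16 with 2-nitrobenzenesulfonylhydrazide (PPh3, DEAD, N-methylmorpholine, −30 °C) inverts C3 and gives the 3β-N-sulfonylhydrazine F7; on warming to rt it loses sulfinic acid to the allylic diazene F8, whose retro-ene loss of N2 delivers hydrogen suprafacially to the β face of C5 and gives 18.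

**Further compounds**
F1 | step 4 | racemic 4-isopropyl-1-methylbicyclo[5.3.0]dec-4-ene-3,10-dione | O=C1CC2(C)C(=O)CCCCC2=C1C(C)C
F2 | step 4 | racemic (1S*,10S*)-10-hydroxy-4-isopropyl-1-methylbicyclo[5.3.0]dec-4-en-3-one | O=C1CC2(C)C(O)CCCCC2=C1C(C)C
F3 | step 4 | (1S)-camphanate of 11 | O=C1C[C@]2(C)[C@@H](OC(=O)[C@@]34CC[C@@](C)(C(=O)O3)C4(C)C)CCCCC2=C1C(C)C
F4 | step 4 | (1S)-camphanate of the enantiomer of 11 | O=C1C[C@@]2(C)[C@H](OC(=O)[C@@]34CC[C@@](C)(C(=O)O3)C4(C)C)CCCCC2=C1C(C)C
F5 | step 7 | 10β-(TBS-oxy)-4-isopropyl-1-methylbicyclo[5.3.0]deca-4,6-dien-3-one | O=C1C[C@]2(C)[C@@H](O[Si](C)(C)C(C)(C)C)CCC=CC2=C1C(C)C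
F6 | step 7 | 6-hydroperoxy-10β-(TBS-oxy) enone | O=C1C[C@]2(C)[C@@H](O[Si](C)(C)C(C)(C)C)CCCC(OO)C2=C1C(C)C
F7 | step 11 | 3β-[N-(2-nitrobenzenesulfonyl)hydrazino] allylic adduct | NN([C@H]1C[C@]2(C)[C@@H](O[Si](C)(C)C(C)(C)C)CCCC(O[Si](CC)(CC)CC)C2=C1C(C)C)S(=O)(=O)c3ccccc3[N+](=O)[O-]
F8 | step 11 | 3β-allylic diazene | N=N[C@H]1C[C@]2(C)[C@@H](O[Si](C)(C)C(C)(C)C)CCCC(O[Si](CC)(CC)CC)C2=C1C(C)C
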